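The route rests on making the C13–C16 bond of the cyclopentanone (ring D) last. Ring A, the oxepane acetal and a cyclohexadiene ring C are built first. The quaternary C8 of ring C carries an α-iodovinyl ketone (C15, C16, C17) that sits 1,3 to C13 across C14. A tin hydride-mediated vinyl radical cyclization then attacks C13, the terminus of the C9=C11–C12=C13 diene. In one operation it closes ring D, sets C13, delivers the C15 ketone with its C16 methylene, and relays the unsaturation to C9=C11, the site of the later oxirane. The precursor is a Birch-derived 1-acylcyclohexadiene; C8 is set by reductive hydroxymethylation of an aromatic lactone temporarily tied to the C1 oxygen.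

Key step: step 13

Remark (assumption): the oxirane is put on as a functional group after the ring system is complete, because an oxirane at C11 would be opened by the C12 allyl radical of step 13.
Remark (locants): ent-kaurane numbering of the target is used throughout. Ring A = C1–C5, C10; C6 = acetal carbon on C5; C7 = OCH2 on C8; ring C = C8, C9, C11–C14; C15 = carbonyl carbon on C8; C16, C17 = its two-carbon tail; C18/C19 = methyls on C4; C20 = methyl on C10. "Cis to C20" means the face of ring A that carries C20.
Remark (step 1): the ligand enantiomer that gives the 3R product is chosen by trial.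

Step 1
Reactants: 1 2,4,4-trimethylcyclohex-2-en-1-one
Product: 3 trimethyl{[(3R)-2,4,4-trimethyl-3-vinylcyclohex-1-en-1-yl]oxy}silane, via dimethylaluminium enolate 2 (not isolated)
Conditions: CH2=CHMgBr, Me2AlCl (gives Me2Al(CH=CH2)), copper thiophene-2-carboxylate (CuTC, 5 mol %), enantiopure phosphoramidite ligand (10 mol %, all-like diastereomer), Et2O, −30 °C; then TMSOTf, THF, −30 → 0 °C
Reagents that add atoms: vinylmagnesium bromide C=C[Mg]Br; trimethylsilyl triflate C[Si](C)(C)OS(=O)(=O)C(F)(F)F
Why: Copper-catalysed asymmetric conjugate addition of an alkenylalane (Alexakis type) is known for α-methyl cyclohexenones; the chiral phosphoramidite–copper complex selects the enone face to set C5 (3R), and silylation of the aluminium enolate fixes the C1=C10 enol ether regiospecifically.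

Step 2
Reactants: 4 methyl 2-iodobenzoate
Product: 6 [2-(methoxycarbonyl)phenyl](2,4,6-trimethoxyphenyl)iodonium tosylate, via hydroxy(tosyloxy)iodoarene 5 (not isolated)
Conditions: mCPBA, TsOH·H2O, MeCN, 55 °C; then 1,3,5-trimethoxybenzene, rt
Reagents that add atoms: p-toluenesulfonic acid Cc1ccc(cc1)S(=O)(=O)O; 1,3,5-trimethoxybenzene COc1cc(OC)cc(OC)c1
Why: One-pot oxidation of the aryl iodide to a Koser-type reagent and electrophilic ligand exchange with trimethoxybenzene gives an unsymmetrical diaryliodonium salt whose trimethoxyphenyl group is a non-transferable dummy; no stereocentre is formed.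

Step 3
Reactants: 3 trimethyl{[(3R)-2,4,4-trimethyl-3-vinylcyclohex-1-en-1-yl]oxy}silane, 6 [2-(methoxycarbonyl)phenyl](2,4,6-trimethoxyphenyl)iodonium tosylate
Product: 8 methyl 2-[(1R,6R)-1,5,5-trimethyl-2-oxo-6-vinylcyclohexyl]benzoate, via lithium enolate 7 (not isolated)
Conditions: MeLi, THF, 0 °C → rt; then 6, THF–DMF, −78 °C → rt
Reagents that add atoms: none
Why: MeLi cleaves the silyl enol ether to the regiodefined lithium enolate, which undergoes metal-free α-arylation with the diaryliodonium salt (ligand coupling on iodine); the electron-poorer, less hindered benzoate ring is transferred to C10 on the face opposite the C5 vinyl group, so the quaternary centre forms with aryl trans and methyl cis to vinyl.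

Step 4
Reactants: 8 methyl 2-[(1R,6R)-1,5,5-trimethyl-2-oxo-6-vinylcyclohexyl]benzoate
Product: 9 methyl 2-[(1R,6R)-3-hydroxy-1,5,5-trimethyl-2-oxo-6-vinylcyclohex-3-en-1-yl]benzoate (diosphenol form of the C1/C2 dione)
Conditions: SeO2, 1,4-dioxane–H2O, 100 °C
Reagents that add atoms: selenium dioxide O=[Se]=O
Why: Riley oxidation: the ketone has a single enolisable α-methylene (C2, since C10 is quaternary), which SeO2 converts into the 1,2-dione, resting as its diosphenol tautomer.

Step 5
Reactants: 9 methyl 2-[(1R,6R)-3-hydroxy-1,5,5-trimethyl-2-oxo-6-vinylcyclohex-3-en-1-yl]benzoate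
Product: 11 4-hydroxy-2,2,10b-trimethyl-1-vinyl-1,2,3,4,4a,10b-hexahydro-6H-benzo[c]chromen-6-one (trans ring fusion; 4-OH, O-5 and 1-vinyl all cis to the 10b-methyl), via diol ester 10 (not isolated)
Conditions: NaBH4, MeOH–CH2Cl2, −20 → 0 °C; then p-TsOH·H2O (cat.), PhMe, 50 °C
Reagents that add atoms: none
Why: Borohydride reduction of the diosphenol (through its keto tautomers) delivers hydride to C1 and C2 from the face opposite the syn-axial C20 and C4 methyl groups, giving the cis-diol on the methyl face (equatorial 1-OH, axial 2-OH); the 1-OH, trans-diequatorial to the aryl group, then lactonises onto the ortho ester under acid catalysis.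

Step 6
Reactants: 11 4-hydroxy-2,2,10b-trimethyl-1-vinyl-1,2,3,4,4a,10b-hexahydro-6H-benzo[c]chromen-6-one
Product: 13 1-(dimethoxymethyl)-4-hydroxy-2,2,10b-trimethyl-1,2,3,4,4a,10b-hexahydro-6H-benzo[c]chromen-6-one (same configuration as 11), via aldehyde 12 (not isolated)
Conditions: O3, CH2Cl2–MeOH, −78 °C; Me2S, → rt; then HC(OMe)3, PPTS (cat.), rt
Reagents that add atoms: ozone [O-][O+]=O; trimethyl orthoformate COC(OC)OC
Why: Ozonolysis with reductive work-up cleaves the only alkene to the C6 aldehyde, which is acetalised in the same pot with the orthoformate; C5 keeps its equatorial substituent, which is also the thermodynamic arrangement should it enolise.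

Step 7
Reactants: 13 1-(dimethoxymethyl)-4-hydroxy-2,2,10b-trimethyl-1,2,3,4,4a,10b-hexahydro-6H-benzo[c]chromen-6-one
Product: 15 1-(dimethoxymethyl)-4-hydroxy-6a-(hydroxymethyl)-2,2,10b-trimethyl-1,2,3,4,4a,6a,9,10b-octahydro-6H-benzo[c]chromen-6-one (6a-CH2OH on the lactone-ring face opposite the 10b-methyl), via dipotassium dienolate 14 (not isolated)
Conditions: K, liq. NH3–THF, t-BuOH (1 equiv), −78 °C; isoprene; NH3 removed; CH2O (gas, from cracked paraformaldehyde), THF, −78 °C; aq. NH4Cl
Reagents that add atoms: formaldehyde C=O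
Why: Birch reduction of the benzoate-type lactone gives the 1,4-dihydro dienolate (protonated at C12), and its aldol addition to formaldehyde at C8 (Birch reductive alkylation, aldol variant) occurs anti to the axial C20 methyl of the trans-fused lactone, which sets the quaternary C8 with C7 on the side of C5.

Step 8
Reactants: 15 1-(dimethoxymethyl)-4-hydroxy-6a-(hydroxymethyl)-2,2,10b-trimethyl-1,2,3,4,4a,6a,9,10b-octahydro-6H-benzo[c]chromen-6-one
Product: 16 oxepane methyl acetal lactone with ring C 9(11),13-diene (C7–O–C6(OMe) bridge closed; C15(=O)–O–C1 lactone kept; free 2-OH)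
Conditions: PPTS (cat.), PhH, 4 Å MS, 50 °C
Reagents that add atoms: none
Why: Acid-catalysed intramolecular transacetalisation: the primary C7 hydroxyl captures the C6 oxocarbenium ion to close the seven-membered oxepane, drawn as the anomer matching the lactol of the target (the anomeric centre equilibrates here and again in step 15); the axial 2-OH cannot reach C6 on the locked chair.

Step 9
Reactants: 16 oxepane methyl acetal lactone with ring C 9(11),13-diene
Product: 17 oxepane methyl acetal lactone with ring C 9(11),12-diene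
Conditions: RuHCl(CO)(PPh3)3 (5 mol %), PhMe, 80 °C
Reagents that add atoms: none
Why: Ruthenium hydride-catalysed alkene isomerisation (hydrometalation/β-hydride elimination) walks the unhindered C13=C14 alkene to C12=C13, into conjugation with the hindered trisubstituted C9=C11 alkene, and the quaternary C8 stops further migration; no stereocentre changes.

Step 10
Reactants: 17 oxepane methyl acetal lactone with ring C 9(11),12-diene
Product: 19 vinyl ketone diol (C8–C(=O)–CH=CH2; 1-OH and 2-OH cis to C20; oxepane methyl acetal; 9(11),12-diene), via bromomagnesium hemiketal 18 (not isolated)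
Conditions: CH2=CHMgBr (2.5 equiv), THF, −78 → −20 °C; aq. NH4Cl at −78 °C
Reagents that add atoms: vinylmagnesium bromide C=C[Mg]Br
Why: Grignard addition to the lactone stops at the magnesium hemiketal, which is stable until the cold quench, so one vinyl group is delivered to the neopentyl C15 carbonyl and the C1 oxygen is released (ketone synthesis from a lactone).

Step 11
Reactants: 19 vinyl ketone diol
Product: 20 vinyl ketone 1,2-diacetate
Conditions: Ac2O, pyridine, DMAP (cat.), CH2Cl2, 0 °C → rt
Reagents that add atoms: acetic anhydride CC(=O)OC(C)=O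
Why: DMAP-catalysed acetylation of both secondary hydroxyls; the hydroxy ketone equilibrates with its cyclic hemiketal and is drained through the open form.

Step 12
Reactants: 20 vinyl ketone 1,2-diacetate
Product: 21 α-iodoenone 1,2-diacetate (C8–C(=O)–C(I)=CH2)
Conditions: I2, DMAP (cat.), K2CO3, THF–H2O, rt
Reagents that add atoms: iodine II
Why: Johnson–Krafft α-iodination of an enone (conjugate addition of DMAP, iodination of the enolate, elimination) iodinates C16 and leaves the unactivated diene untouched.

Step 13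
Reactants: 21 α-iodoenone 1,2-diacetate
Product: 24 1,2-diacetoxy-6-methoxy-6,7-epoxy-6,7-seco-ent-kaura-9(11),16-dien-15-one (acetates cis to C20), via vinyl radical 22 (not isolated), via allyl radical 23 (not isolated)
Conditions: Bu3SnH (1.1 equiv, syringe pump), AIBN (cat.), PhH (0.01 M), 80 °C
Reagents that add atoms: none
Why: Bu3Sn• abstracts iodine from 21 to give the α-keto vinyl radical 22, which adds 5-exo-trig to C13, the terminus of the C9=C11–C12=C13 diene lying 1,3 to the C15 acyl group across C14; the resulting allyl radical 23 (C12–C11–C9) takes hydrogen from Bu3SnH at its less hindered secondary end C12, leaving the C9=C11 alkene. The closest known reaction type is the tin hydride-mediated vinyl radical cyclization of 2-haloallyl units onto cyclohexenes, used to build bicyclo[3.2.1]octanes with an exocyclic methylene. Ring D (C8–C14–C13–C16–C15) closes in the 5-exo mode through the in-plane σ-orbital at C16, so the flat methylenecyclopentanone geometry of the product is already present in the transition state, whereas 6-endo attack at C12 would give an unstabilised radical. C13 is the only new stereocentre and is fixed by the tether: the acyl group on C8 can reach only its own face of ring C, so the C15–C16 bridge is cis by necessity. The selectivity needed is C13 over C12 and hydrogen delivery at C12 rather than C9; the allylic stabilisation at the diene terminus secures the first, and the two quaternary neighbours of C9 (C8 and C10) secure the second.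

Step 14
Reactants: 24 1,2-diacetoxy-6-methoxy-6,7-epoxy-6,7-seco-ent-kaura-9(11),16-dien-15-one
Product: 25 (16R)-1,2-diacetoxy-6-methoxy-6,7-epoxy-6,7-seco-ent-kaur-9(11)-en-15-one (C17 methyl endo, cis to C12)
Conditions: H2 (1 atm), RhCl(PPh3)3 (10 mol %), PhH–EtOH, rt
Reagents that add atoms: none
Why: Homogeneous hydrogenation with RhCl(PPh3)3 reduces the 1,1-disubstituted enone alkene and not the hindered trisubstituted C9=C11 alkene; hydrogen reaches C16 from the exo face (the side of C14), away from the C9–C11–C12 bridge, so the methyl C17 ends endo (16R).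

Step 15
Reactants: 25 (16R)-1,2-diacetoxy-6-methoxy-6,7-epoxy-6,7-seco-ent-kaur-9(11)-en-15-one
Product: 26 (16R)-1,2-diacetoxy-6-hydroxy-6,7-epoxy-6,7-seco-ent-kaur-9(11)-en-15-one (lactol)
Conditions: 1 M aq. HCl, THF, 40 °C
Reagents that add atoms: water O
Why: Acid hydrolysis of the cyclic methyl acetal gives the lactol, whose anomeric centre C6 settles under thermodynamic control; acetates, ketone and the hindered alkene tolerate dilute acid.

Step 16
Reactants: 26 (16R)-1,2-diacetoxy-6-hydroxy-6,7-epoxy-6,7-seco-ent-kaur-9(11)-en-15-one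
Product: 27 CNP0210140.1 (9,11-epoxide on the face of C14 and C20)
Conditions: dimethyldioxirane (acetone solution, 1.2 equiv), CH2Cl2, −20 → 0 °C
Reagents that add atoms: dimethyldioxirane CC1(C)OO1
Why: Dimethyldioxirane epoxidises the electron-rich trisubstituted C9=C11 alkene (no Baeyer–Villiger risk for the ketone) from the exo face of the bicyclo[3.2.1]octene, the side of the one-carbon bridge C14, because the endo face is covered by the C15–C16 bridge and its endo methyl C17; this sets C9 and C11.

Compound list
1 | 2,4,4-trimethylcyclohex-2-en-1-one | CC1=CC(C)(C)CCC1=O | starting material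
2 | dimethylaluminium enolate of (3R)-2,4,4-trimethyl-3-vinylcyclohexanone | C1CC(C)(C)[C@@H](C=C)C(C)=C1O[Al](C)C | intermediate (not isolated)
3 | trimethyl{[(3R)-2,4,4-trimethyl-3-vinylcyclohex-1-en-1-yl]oxy}silane | C1CC(C)(C)[C@@H](C=C)C(C)=C1O[Si](C)(C)C | intermediate
4 | methyl 2-iodobenzoate | COC(=O)c1ccccc1I | starting material
5 | methyl 2-[hydroxy(tosyloxy)iodo]benzoate | COC(=O)c1ccccc1I(O)OS(=O)(=O)c1ccc(C)cc1 | intermediate (not isolated)
6 | [2-(methoxycarbonyl)phenyl](2,4,6-trimethoxyphenyl)iodonium tosylate | COC(=O)c1ccccc1[I+]c1c(OC)cc(OC)cc1OC.Cc1ccc(cc1)S(=O)(=O)[O-] | intermediate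
7 | lithium (3R)-2,4,4-trimethyl-3-vinylcyclohex-1-en-1-olate | C1CC(C)(C)[C@@H](C=C)C(C)=C1O[Li] | intermediate (not isolated)
8 | methyl 2-[(1R,6R)-1,5,5-trimethyl-2-oxo-6-vinylcyclohexyl]benzoate | C1CC(C)(C)[C@@H](C=C)[C@](C)(c2ccccc2C(=O)OC)C1=O | intermediate
9 | methyl 2-[(1R,6R)-3-hydroxy-1,5,5-trimethyl-2-oxo-6-vinylcyclohex-3-en-1-yl]benzoate | OC1=CC(C)(C)[C@@H](C=C)[C@](C)(c2ccccc2C(=O)OC)C1=O | intermediate
10 | methyl 2-[2,3-dihydroxy-1,5,5-trimethyl-6-vinylcyclohexyl]benzoate (both OH cis to the 1-methyl, aryl trans to vinyl) | O[C@H]1CC(C)(C)[C@@H](C=C)[C@](C)(c2ccccc2C(=O)OC)[C@H]1O | intermediate (not isolated)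
11 | 4-hydroxy-2,2,10b-trimethyl-1-vinyl-1,2,3,4,4a,10b-hexahydro-6H-benzo[c]chromen-6-one (trans-fused; 4-OH, O-5, 1-vinyl cis to 10b-methyl) | O[C@H]1CC(C)(C)[C@@H](C=C)[C@](C)(c2ccccc2C(=O)O3)[C@H]13 | intermediate
12 | 4-hydroxy-2,2,10b-trimethyl-6-oxo-1,2,3,4,4a,10b-hexahydro-6H-benzo[c]chromene-1-carbaldehyde | O[C@H]1CC(C)(C)[C@@H](C=O)[C@](C)(c2ccccc2C(=O)O3)[C@H]13 | intermediate (not isolated)
13 | 1-(dimethoxymethyl)-4-hydroxy-2,2,10b-trimethyl-1,2,3,4,4a,10b-hexahydro-6H-benzo[c]chromen-6-one | O[C@H]1CC(C)(C)[C@@H](C(OC)OC)[C@](C)(c2ccccc2C(=O)O3)[C@H]13 | intermediate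
14 | dipotassium salt: C2 alkoxide and cross-conjugated C8=C15 dienolate of the 1,4-dihydro lactone | [K+].[K+].[O-][C@H]1CC(C)(C)[C@@H](C(OC)OC)[C@](C)(C2=CCC=CC2=C([O-])O3)[C@H]13 | intermediate (not isolated)
15 | 1-(dimethoxymethyl)-4-hydroxy-6a-(hydroxymethyl)-2,2,10b-trimethyl-1,2,3,4,4a,6a,9,10b-octahydro-6H-benzo[c]chromen-6-one | O[C@H]1CC(C)(C)[C@@H](C(OC)OC)[C@](C)(C2=CCC=C[C@@]2(CO)C(=O)O3)[C@H]13 | intermediate
16 | oxepane methyl acetal lactone, ring C 9(11),13-diene | O[C@H]1CC(C)(C)[C@H]2[C@H](OC)OC[C@]3(C=CCC=C3[C@]2(C)[C@H]1O4)C4=O | intermediate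
17 | oxepane methyl acetal lactone, ring C 9(11),12-diene | O[C@H]1CC(C)(C)[C@H]2[C@H](OC)OC[C@]3(CC=CC=C3[C@]2(C)[C@H]1O4)C4=O | intermediate
18 | bis(bromomagnesium) salt of the vinyl hemiketal adduct of 17 | Br[Mg]O[C@H]1CC(C)(C)[C@H]2[C@H](OC)OC[C@]3(CC=CC=C3[C@]2(C)[C@H]1O4)C4(O[Mg]Br)C=C | intermediate (not isolated)
19 | vinyl ketone diol (may rest partly as the C1–O–C15 hemiketal) | O[C@H]1CC(C)(C)[C@H]2[C@H](OC)OC[C@]3(CC=CC=C3[C@]2(C)[C@H]1O)C(=O)C=C | intermediate
20 | vinyl ketone 1,2-diacetate | CC(=O)O[C@H]1CC(C)(C)[C@H]2[C@H](OC)OC[C@]3(CC=CC=C3[C@]2(C)[C@H]1OC(C)=O)C(=O)C=C | intermediate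
21 | α-iodoenone 1,2-diacetate | CC(=O)O[C@H]1CC(C)(C)[C@H]2[C@H](OC)OC[C@]3(CC=CC=C3[C@]2(C)[C@H]1OC(C)=O)C(=O)C(I)=C | intermediate
22 | α-keto vinyl radical at C16 | CC(=O)O[C@H]1CC(C)(C)[C@H]2[C@H](OC)OC[C@]3(CC=CC=C3[C@]2(C)[C@H]1OC(C)=O)C(=O)[C]=C | intermediate (not isolated)
23 | ring D-closed allyl radical (C12–C11–C9) | CC(=O)O[C@H]1CC(C)(C)[C@H]2[C@H](OC)OC[C@@]34C[C@@H]([CH]C=C3[C@]2(C)[C@H]1OC(C)=O)C(=C)C4=O | intermediate (not isolated)
24 | 1,2-diacetoxy-6-methoxy-6,7-epoxy-6,7-seco-ent-kaura-9(11),16-dien-15-one | CC(=O)O[C@H]1CC(C)(C)[C@H]2[C@H](OC)OC[C@@]34C[C@@H](CC=C3[C@]2(C)[C@H]1OC(C)=O)C(=C)C4=O | intermediate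
25 | (16R)-1,2-diacetoxy-6-methoxy-6,7-epoxy-6,7-seco-ent-kaur-9(11)-en-15-one | CC(=O)O[C@H]1CC(C)(C)[C@H]2[C@H](OC)OC[C@@]34C[C@@H](CC=C3[C@]2(C)[C@H]1OC(C)=O)[C@@H](C)C4=O | intermediate
26 | (16R)-1,2-diacetoxy-6-hydroxy-6,7-epoxy-6,7-seco-ent-kaur-9(11)-en-15-one | CC(=O)O[C@H]1CC(C)(C)[C@H]2[C@H](O)OC[C@@]34C[C@@H](CC=C3[C@]2(C)[C@H]1OC(C)=O)[C@@H](C)C4=O | intermediate
27 | CNP0210140.1 | CC(=O)O[C@H]1CC(C)(C)[C@H]2[C@H](O)OC[C@@]34C[C@@H](C[C@H]5O[C@]53[C@]2(C)[C@H]1OC(C)=O)[C@@H](C)C4=O | target

Total step count: 16. Longest linear sequence: 15 steps (1 → 27 through steps 1 and 3–16; step 2 is a one-step side branch from 4).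

Steps most likely to fail

Step 13 (key step). The conjugated α-keto vinyl radical may be reduced by Bu3SnH before it reaches C13, or may close at C12 (6-endo) to a bicyclo[2.2.2]octene; on heating, the enone of 21 could also add across the diene in a Diels–Alder sense. The fallback sets out from 21. Luche reduction (NaBH4, CeCl3·7H2O, MeOH, −40 °C) gives the allylic alcohol, the 15-hydroxy-16-iodo-16-ene F2 (C15 epimers). Its unconjugated σ-vinyl radical is cyclised with Bu3SnH/AIBN (the classical 2-haloallyl closure onto a cyclohexene) to the 15-hydroxy-9(11),16-diene F3. Oxidation with Dess–Martin periodinane then comes back to the route at 24.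

Step 3. O-arylation or electron-transfer decomposition of the iodonium salt may outrun C–C coupling at the crowded tetrasubstituted enolate carbon, and facial selectivity may erode. The fallback sets out from 3 and forms the same C9–C10 bond by palladium-catalysed cross-coupling of the tin enolate made in the flask (methyl 2-bromobenzoate, Pd(OAc)2, P(t-Bu)3, Bu3SnF, PhMe, 85 °C; Kuwajima–Urabe type). It comes back at 8 and makes no compound outside the list, F0.

Step 7. The lactone carbonyl may be over-reduced, formaldehyde may be reduced by residual metal, or the hydroxymethyl group may be lost by retro-aldol on warming. The fallback sets out from 13: Birch reduction with NH4Cl quench gives the protonated 6a,9-dihydro lactone F1 (C8–H). This is deprotonated with LDA (2.2 equiv, THF, −78 °C) and the lithium enolate is hydroxymethylated with monomeric formaldehyde under metal-free and ammonia-free conditions, coming back at 15.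

Further compounds
F0 | step 3 | none | none
F1 | step 7 | 1-(dimethoxymethyl)-4-hydroxy-2,2,10b-trimethyl-1,2,3,4,4a,6a,9,10b-octahydro-6H-benzo[c]chromen-6-one (C6a–H, both epimers) | O[C@H]1CC(C)(C)[C@@H](C(OC)OC)[C@](C)(C2=CCC=CC2C(=O)O3)[C@H]13
F2 | step 13 | 15-hydroxy-16-iodo allylic alcohol from 21 (C15 epimers) | CC(=O)O[C@H]1CC(C)(C)[C@H]2[C@H](OC)OC[C@]3(CC=CC=C3[C@]2(C)[C@H]1OC(C)=O)C(O)C(I)=C
F3 | step 13 | 1,2-diacetoxy-15-hydroxy-6-methoxy-6,7-epoxy-6,7-seco-ent-kaura-9(11),16-diene (C15 epimers) | CC(=O)O[C@H]1CC(C)(C)[C@H]2[C@H](OC)OC[C@@]34C[C@@H](CC=C3[C@]2(C)[C@H]1OC(C)=O)C(=C)C4O
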